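## The problem

The target is a C2-symmetric dimer in which two (3R)-7,3'-dihydroxy-2'-methoxyisoflavan units are joined by a diaryl ether oxygen between their C4' carbons, so each ring B carries four contiguous substituents: C3 at C1', OMe at C2', OH at C3' and the bridging oxygen at C4'. The only stereocentres are the two C3 carbons, both R; they lie ten bonds apart across two arenes and cannot control each other, so each must be set by an external chiral element, most economically in one twofold reaction on a symmetric precursor. C3 is a benzylic methine between the C2 and C4 methylenes; it is configurationally safe in the target but labile whenever C2 or C4 is at the carbonyl level. The two ring B oxygens must be told apart (methyl on O2', hydrogen on O3'). A closing Lewis-acid demethylation would not spare the 2'-methyl ether, so the free hydroxyls must emerge from groups that leave under neutral conditions. The diaryl ether is inert and can be made first. The enabling feature is that C1', which holds C3, is ortho to O2', and O2' neighbours O3'. This is the array left by ortho-Claisen rearrangement of a catechol monoallyl ether with the allyl group on O2' and the free phenol at O3'; C1' is the only open ortho position and is para to the C4' oxygen.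

## Retrosynthesis

Target 28 is traced to its tetrabenzyl ether 27 by cutting four O–benzyl bonds. One neutral hydrogenolysis then frees the 7- and 3'-hydroxyls together and leaves the 2'-methyl ethers alone. No skeletal bond is involved.

In 27 the two O1–C8a bonds are cut, giving the bis(primary alcohol) bis(aryl bromide) 26. Cutting O1–C2 instead would need a free ring A phenol orthogonal to the 7- and 3'-oxygens, a third phenol protecting group. The aryl bromide is a silent spectator until it is needed. The forward reaction is a twofold intramolecular copper-catalysed O-arylation closing six-membered rings.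

The C2 hydroxymethyl groups of 26 are traced through dialdehyde 25 and tetraol 24 to the vinyl groups of 23, with one carbon excised per half. This is what a [3,3] shift leaves behind. The forward sequence must not let the α-aryl aldehyde 25 enolise.

The methyl ethers on O2' and benzyl ethers on O3' of 23 are removed in turn, through 22, to the bis-catechol 21. The forward reactions must distinguish two neighbouring phenols; the argument rests on their different acidity and shielding.

Key cut: both C3–C1' bonds of 21 are broken and each allyl unit is reattached through its other terminus to O2', giving the achiral bis(catechol monoallyl ether) 18. Neighbouring cuts (C4–C4a by conjugate arylation, C3–H by protonation or hydrogenation) leave the hindered aryl–C3 bond to be made separately and give no handle on the oxygen pattern. The Claisen cut uses that pattern as its directing element. It forms the congested C1'–C3 bond intramolecularly without prefunctionalising C1', and it sets both stereocentres under control of a chiral boron reagent bound to the free 3'-phenol. The forward reaction needs geometrically pure E alkenes, free 3'-hydroxyls and a single open ortho position.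

The two O2'–allyl bonds of 18 are cut, via the bis(MOM ether) 17, to one molecule of the core diol 16 and two molecules of the E-allylic bromide 8, one for each outer phenol. MOM on the inner oxygen keeps the two oxygens of each ring distinct and leaves under acid that an aryl allyl ether tolerates.

In 16 the outer C–OH bonds are cut back to the bis(MOM ether) 13. Introducing this oxygen last, by metalation directed by the inner MOM ether, makes the inner/outer differentiation automatic. Masking near-equivalent hydroxyls after both are in place would not. Compound 13 comes from diphenol 12 and its dimethyl ether 11, whose diaryl ether bond is cut to 2-methoxyphenol 9 and 2-bromoanisole 10 (Ullmann coupling).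

Bromide 8 is traced to the E-allylic alcohol 7 and this to the propargylic alcohol 6, the alkyne serving as a precursor of a pure E alkene. The benzylic C–C(sp) bond of 6 is cut to benzylic bromide 4 and propargyl alcohol 5. Compound 4 comes from alcohol 3, aldehyde 2 and 2-bromo-4-hydroxybenzaldehyde 1.

## Roads not taken

Alternative 1: The cut is O1–C8a together with the aromaticity of ring A. Each ring A is carried as a 3-ethoxycyclohex-2-enone alkylated at C6 by the C4 methylene, as in the open precursor A2. Aqueous acid would hydrolyse the enol ethers of A2, and the pendant C2 hydroxyl would condense with the carbonyl next to the alkylated carbon. This closes both dihydropyrans as the bicyclic vinylogous esters A1; dehydrogenation would then give the 7-hydroxy arenes.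
- Merits: the C–O bond forms without a transition metal, no aryl bromide is carried, and the 7-hydroxyl appears unprotected, saving a protecting group against the chosen plan.
- Weak points: the step sets no stereocentre, so C3 would have to arrive in an enantioenriched alkylating chain. Each half gains an uncontrolled C4a centre, so A1 is a mixture of diastereomers until aromatisation. Kinetic enolate alkylation with a β-branched electrophile is slow. The closing dehydrogenation must spare two very electron-rich B rings and their benzyl ethers.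
- Comparison: the ring closure itself is at least as reliable as the copper-catalysed one. The chosen plan sets against it an aromatic ring A from the start, no late oxidation-state adjustment, and both stereocentres set in the step that makes C3–C1'.

Alternative 2: The cut is the two C3'–O bonds. The 3'-deoxy bis-isoflavan A4 would be lithiated at C3', between the 2'-methoxy and 4'-aryloxy groups, on both B rings (s-BuLi, TMEDA). The dianion would be trapped with B(OMe)3 and oxidised with H2O2 to the bis(silyl ether) A3 of the target.
- Merits: the 2'-OMe/3'-OH distinction is automatic, because the methyl ether is present from the start and the hydroxyl enters last. This is where the chosen plan is weakest (step 14), and on this point the alternative is better.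
- Weak points: the step creates no stereocentre, so A4 needs its own asymmetric synthesis of both C3 centres. Competing deprotonation is possible at C8 of ring A (between O1 and the silyloxy group), at C5', or at the benzylic C3–H, which would erode configuration. It is a strongly basic, twofold reaction on the most advanced intermediate.
- Comparison: the chosen plan uses the same metalation–oxidation logic early (step 10), on the simple achiral ether 13 where a mis-lithiation costs little. It then uses the resulting dioxygen pattern to direct the asymmetric C–C bond formation.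

Alternative 3: The cut is C4–C4a with the C3–H bond. The ring A boronic acid A7 would add through an aryl–rhodium species to the methylene of each α-arylacrylate unit of A6. The rhodium enolate would be protonated at C3 under chiral diphosphine control, giving the bis(ester) A5. Ester reduction and ring closure from the ring A phenol would follow.
- Merits: chirality is catalytic, whereas the chosen plan uses a stoichiometric (recoverable) chiral ligand. Ring A is joined in the stereodefining step, no carbon is excised, and the 2'-OMe/3'-OBn pattern is fixed on an achiral core without a regioselective protection. In step economy and atom economy this road is better.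
- Weak points: enantioselective protonation is far less developed for α-aryl enolates than for α-amino or α-alkyl ones. The stereocentre of A5 is an acidic α-aryl ester position under the basic coupling conditions. The ortho-substituted acrylate A6 is twisted and prone to polymerise, and the ortho-alkoxy boronic acid A7 to protodeboronate.
- Comparison: the chosen plan sets against the catalytic economy a reaction with direct precedent on catechol monoallyl ethers, and a stereocentre that is not enolisable when formed. It does become α to an aldehyde once, in step 17, and that is flagged below.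

Key step: step 13

Assumption: with E-configured allyl termini the (S,S)-bromoborane is taken to deliver the (S)-configured benzylic carbons of 21 (the arrangement that becomes 3R in the target). Both enantiomers of the diamine are available, so the antipodal reagent would be used if the sense proves opposite.

## Route

Step 1
Reactants: 1 2-bromo-4-hydroxybenzaldehyde
Product: 2 4-(benzyloxy)-2-bromobenzaldehyde
Conditions: BnBr, K2CO3, DMF, rt
Reagents that add atoms: benzyl bromide, BrCc1ccccc1
Why: Williamson etherification of an acidic para-formyl phenol; benzyl survives every later step and leaves by hydrogenolysis at the end.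

Step 2
Reactants: 2 4-(benzyloxy)-2-bromobenzaldehyde
Product: 3 [4-(benzyloxy)-2-bromophenyl]methanol
Conditions: NaBH4, MeOH/THF, 0 °C
Reagents that add atoms: none
Why: Borohydride reduction of an aryl aldehyde; the aryl bromide and benzyl ether are inert.

Step 3
Reactants: 3 [4-(benzyloxy)-2-bromophenyl]methanol
Product: 4 4-(benzyloxy)-2-bromo-1-(bromomethyl)benzene
Conditions: PBr3, CH2Cl2, 0 °C
Reagents that add atoms: phosphorus tribromide, BrP(Br)Br
Why: Standard conversion of a benzylic alcohol into its bromide through the phosphite ester; the para-alkoxybenzyl bromide is used without storage.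

Step 4
Reactants: 4 4-(benzyloxy)-2-bromo-1-(bromomethyl)benzene; 5 prop-2-yn-1-ol
Product: 6 4-[4-(benzyloxy)-2-bromophenyl]but-2-yn-1-ol
Conditions: CuI (cat.), NaI (cat.), Cs2CO3, MeCN, rt
Reagents that add atoms: none
Why: Copper-mediated alkylation of a terminal alkyne (copper acetylide) with a benzylic halide, the sp–sp3 coupling used for skipped diynes and benzyl alkynes; the carbonate base and room temperature leave the aryl bromide untouched.

Step 5
Reactants: 6 4-[4-(benzyloxy)-2-bromophenyl]but-2-yn-1-ol
Product: 7 (2E)-4-[4-(benzyloxy)-2-bromophenyl]but-2-en-1-ol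
Conditions: NaAlH2(OCH2CH2OCH3)2, THF, 0 °C; aq. potassium sodium tartrate
Reagents that add atoms: none
Why: Alkoxide-directed trans-hydroalumination of a propargylic alcohol and protonolysis give the E-allylic alcohol as a single geometric isomer, which the key step requires; aryl bromides tolerate the reagent at 0 °C.

Step 6
Reactants: 7 (2E)-4-[4-(benzyloxy)-2-bromophenyl]but-2-en-1-ol
Product: 8 4-(benzyloxy)-2-bromo-1-[(2E)-4-bromobut-2-en-1-yl]benzene
Conditions: CBr4, PPh3, CH2Cl2, 0 °C
Reagents that add atoms: carbon tetrabromide, BrC(Br)(Br)Br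
Why: Appel bromination of a primary allylic alcohol is neutral and proceeds without allylic transposition or loss of alkene geometry.

Step 7
Reactants: 9 2-methoxyphenol; 10 1-bromo-2-methoxybenzene
Product: 11 1,1'-oxybis(2-methoxybenzene)
Conditions: CuI (cat.), picolinic acid, K3PO4, DMSO, 90 °C
Reagents that add atoms: none
Why: Ullmann-type diaryl ether synthesis; the copper–picolinic acid system is established for partners that each carry an ortho substituent.

Step 8
Reactants: 11 1,1'-oxybis(2-methoxybenzene)
Product: 12 2,2'-oxydiphenol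
Conditions: BBr3, CH2Cl2, −78 °C → rt; H2O
Reagents that add atoms: none
Why: Lewis-acid cleavage of aryl methyl ethers; the diaryl ether has no alkyl carbon for bromide to attack and stays intact.

Step 9
Reactants: 12 2,2'-oxydiphenol
Product: 13 1,1'-oxybis[2-(methoxymethoxy)benzene]
Conditions: MOMCl, i-Pr2NEt, CH2Cl2, 0 °C → rt
Reagents that add atoms: chloromethyl methyl ether, COCCl
Why: Acetal protection of both phenols; MOM is the strongest director for the next step, does not migrate between neighbouring oxygens, and leaves under mild acid that an aryl allyl ether survives.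

Step 10
Reactants: 13 1,1'-oxybis[2-(methoxymethoxy)benzene]
Product: 16 3,3'-oxybis[2-(methoxymethoxy)phenol], via 3,3'-dilithio species 14 (not isolated), via bis(dimethyl boronate) 15 (not isolated)
Conditions: n-BuLi, TMEDA, THF, −20 → 0 °C; B(OMe)3, −78 °C → rt; H2O2, aq. NaOH, 0 °C
Reagents that add atoms: hydrogen peroxide, OO
Why: Directed ortho-metalation: the chelating MOM ether directs lithiation to its only free ortho position on each ring, and the aryllithium is trapped as the boronate and oxidised with 1,2-aryl migration to the phenol. The outer oxygen thus enters already distinguished from the MOM-protected inner one.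

Step 11
Reactants: 16 3,3'-oxybis[2-(methoxymethoxy)phenol]; 8 4-(benzyloxy)-2-bromo-1-[(2E)-4-bromobut-2-en-1-yl]benzene (2 equiv)
Product: 17 bis{3-{[(2E)-4-(4-benzyloxy-2-bromophenyl)but-2-en-1-yl]oxy}-2-(methoxymethoxy)phenyl} ether
Conditions: 8 (2.2 equiv), K2CO3, DMF, rt
Reagents that add atoms: second equivalent of allylic bromide 8, BrC/C=C/Cc1ccc(OCc2ccccc2)cc1Br
Why: Twofold Williamson alkylation: each of the two phenoxides of 16 takes up one molecule of the primary allylic bromide 8 by direct SN2 displacement, so two molecules of 8 are built into 17 and the mono-ether reacts on in the same flask. The mild carbonate base at room temperature keeps the E geometry and does not move the alkene into conjugation.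

Step 12
Reactants: 17 bis{3-{[(2E)-4-(4-benzyloxy-2-bromophenyl)but-2-en-1-yl]oxy}-2-(methoxymethoxy)phenyl} ether
Product: 18 bis{3-{[(2E)-4-(4-benzyloxy-2-bromophenyl)but-2-en-1-yl]oxy}-2-hydroxyphenyl} ether
Conditions: HCl (cat.), MeOH/THF, 40 °C
Reagents that add atoms: none
Why: Acid-catalysed acetal exchange removes the aryl MOM ethers as dimethoxymethane; aryl allyl ethers, benzyl ethers and the alkene are stable to dilute methanolic acid.

Step 13
Reactants: 18 bis{3-{[(2E)-4-(4-benzyloxy-2-bromophenyl)but-2-en-1-yl]oxy}-2-hydroxyphenyl} ether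
Product: 21 bis{4-[(2S)-1-(4-benzyloxy-2-bromophenyl)but-3-en-2-yl]-2,3-dihydroxyphenyl} ether, via bis(aryloxyborane) 19 (not isolated), via rearranged bis(aryloxyborane) 20 (not isolated)
Conditions: (4S,5S)-2-bromo-4,5-diphenyl-1,3-ditosyl-1,3,2-diazaborolidine (3 equiv; made first in the flask from (S,S)-TsNHCH(Ph)CH(Ph)NHTs and BBr3, CH2Cl2), Et3N, CH2Cl2, −78 → −45 °C; H2O
Reagents that add atoms: none
Why: Each free 3'-phenol displaces bromide from boron (Et3N takes up HBr) to give 19, in which the electron-poor tricoordinate boron is chelated by the neighbouring allyl ether oxygen; this polarises the O–CH2 bond and lets the charge-accelerated aromatic Claisen rearrangement run far below its thermal threshold. The allyl terminus bonds to C1' through a chair-like six-centre transition state, the dienone tautomerises to the boron-bound catechol 20, and aqueous work-up releases 21 and the recoverable bis(sulfonamide). The closest known reaction is this same enantioselective Claisen rearrangement of catechol monoallyl ethers promoted by a stoichiometric chiral B-bromodiazaborolidine, here applied twice in one molecule. No ring is closed. Each C3 stereocentre is set by reagent control: the tosyl groups, held anti to the ring phenyls, leave one quadrant open for the chelated allyl chain, so one enantioface of the E-configured terminus is presented to C1', and the two sites are too far apart to influence each other. Regioselectivity is secured by the substrate, since C1' is the only unsubstituted carbon ortho to the allyloxy group and is activated by the para aryloxy oxygen, and the low temperature excludes para and abnormal Claisen pathways. The enantiofacial selectivity needed rests on the pure E alkene from step 5 and on the reagent; because two centres are set, a mis-set terminus ends mainly in the separable meso diastereomer, which raises the enantiomeric purity of the C2-symmetric product. Benzyl ethers and aryl bromides are not attacked by this attenuated boron Lewis acid at −45 °C.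

Step 14
Reactants: 21 bis{4-[(2S)-1-(4-benzyloxy-2-bromophenyl)but-3-en-2-yl]-2,3-dihydroxyphenyl} ether
Product: 22 bis{2-(benzyloxy)-4-[(2S)-1-(4-benzyloxy-2-bromophenyl)but-3-en-2-yl]-3-hydroxyphenyl} ether
Conditions: BnBr (1 equiv per catechol), Li2CO3, DMF, 40 °C
Reagents that add atoms: benzyl bromide, BrCc1ccccc1
Why: Williamson monoalkylation of a catechol at its more acidic oxygen under a weak base: the 3'-oxygen anion is stabilised by the inductively withdrawing aryloxy neighbour and a hydrogen bond from the 2'-hydroxyl, whereas the 2'-oxygen sits beside the electron-releasing branched side chain that also shields it. With a carbonate too weak to form the dianion, the 3'-O-benzyl ether should dominate.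

Step 15
Reactants: 22 bis{2-(benzyloxy)-4-[(2S)-1-(4-benzyloxy-2-bromophenyl)but-3-en-2-yl]-3-hydroxyphenyl} ether
Product: 23 bis{2-(benzyloxy)-4-[(2S)-1-(4-benzyloxy-2-bromophenyl)but-3-en-2-yl]-3-methoxyphenyl} ether
Conditions: MeI, K2CO3, DMF, rt
Reagents that add atoms: iodomethane, CI
Why: Williamson methylation of the one remaining, hindered phenol in each half; benzyl cannot migrate, so the 2'-OMe/3'-OBn pattern of the target is fixed here.

Step 16
Reactants: 23 bis{2-(benzyloxy)-4-[(2S)-1-(4-benzyloxy-2-bromophenyl)but-3-en-2-yl]-3-methoxyphenyl} ether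
Product: 24 bis{2-(benzyloxy)-4-[(2R)-1-(4-benzyloxy-2-bromophenyl)-3,4-dihydroxybutan-2-yl]-3-methoxyphenyl} ether (both configurations at each new carbinol carbon)
Conditions: OsO4 (cat.), NMO, acetone/H2O, rt
Reagents that add atoms: N-methylmorpholine N-oxide, C[N+]1([O-])CCOCC1 (terminal oxidant, oxygen delivered through OsO4); water, O
Why: Catalytic OsO4 dihydroxylation with an amine N-oxide reoxidant is selective for the monosubstituted alkenes over the electron-rich arenes. The new carbinol configuration is irrelevant because those carbons are cleaved next, and isolating the diol removes the amine base before an enolisable aldehyde is made.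

Step 17
Reactants: 24 bis{2-(benzyloxy)-4-[(2R)-1-(4-benzyloxy-2-bromophenyl)-3,4-dihydroxybutan-2-yl]-3-methoxyphenyl} ether
Product: 26 bis{2-(benzyloxy)-4-[(2R)-1-(4-benzyloxy-2-bromophenyl)-3-hydroxypropan-2-yl]-3-methoxyphenyl} ether, via dialdehyde 25 (not isolated)
Conditions: NaIO4, THF/pH 7 phosphate buffer, 0 °C; then NaBH4 added to the same flask, 0 °C
Reagents that add atoms: none
Why: Periodate glycol cleavage under buffered neutral conditions gives the α-aryl aldehyde 25, which borohydride reduces in the same flask before it can enolise, so C3 keeps its configuration; the primary alcohol formed is the C2–OH of the isoflavan.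

Step 18
Reactants: 26 bis{2-(benzyloxy)-4-[(2R)-1-(4-benzyloxy-2-bromophenyl)-3-hydroxypropan-2-yl]-3-methoxyphenyl} ether
Product: 27 bis{2-(benzyloxy)-4-[(3R)-7-(benzyloxy)-3,4-dihydro-2H-chromen-3-yl]-3-methoxyphenyl} ether
Conditions: CuI (cat.), 3,4,7,8-tetramethyl-1,10-phenanthroline, Cs2CO3, toluene, 110 °C
Reagents that add atoms: none
Why: Intramolecular Ullmann-type C–O coupling of a primary alcohol with an ortho-tethered aryl bromide closes each dihydropyran by six-membered ring formation (O1–C8a); C3 is β to the reacting oxygen and not acidic, so the carbonate base leaves it untouched.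

Step 19
Reactants: 27 bis{2-(benzyloxy)-4-[(3R)-7-(benzyloxy)-3,4-dihydro-2H-chromen-3-yl]-3-methoxyphenyl} ether
Product: 28 bis{2-hydroxy-4-[(3R)-7-hydroxy-3,4-dihydro-2H-chromen-3-yl]-3-methoxyphenyl} ether (CNP0116832.1)
Conditions: H2 (1 atm), Pd/C, EtOAc/MeOH, rt
Reagents that add atoms: none
Why: Hydrogenolysis of the four benzyl ethers over palladium on carbon under neutral conditions frees the 7- and 3'-hydroxyls; the methyl ethers, the diaryl ether and the alkyl aryl ether of ring C are inert.

## Compound list

1 | 2-bromo-4-hydroxybenzaldehyde | O=Cc1ccc(O)cc1Br | starting material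
2 | 4-(benzyloxy)-2-bromobenzaldehyde | O=Cc1ccc(OCc2ccccc2)cc1Br | intermediate
3 | [4-(benzyloxy)-2-bromophenyl]methanol | OCc1ccc(OCc2ccccc2)cc1Br | intermediate
4 | 4-(benzyloxy)-2-bromo-1-(bromomethyl)benzene | BrCc1ccc(OCc2ccccc2)cc1Br | intermediate
5 | prop-2-yn-1-ol (propargyl alcohol) | C#CCO | starting material
6 | 4-[4-(benzyloxy)-2-bromophenyl]but-2-yn-1-ol | OCC#CCc1ccc(OCc2ccccc2)cc1Br | intermediate
7 | (2E)-4-[4-(benzyloxy)-2-bromophenyl]but-2-en-1-ol | OC/C=C/Cc1ccc(OCc2ccccc2)cc1Br | intermediate
8 | 4-(benzyloxy)-2-bromo-1-[(2E)-4-bromobut-2-en-1-yl]benzene | BrC/C=C/Cc1ccc(OCc2ccccc2)cc1Br | intermediate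
9 | 2-methoxyphenol | COc1ccccc1O | starting material
10 | 1-bromo-2-methoxybenzene | COc1ccccc1Br | starting material
11 | 1,1'-oxybis(2-methoxybenzene) | COc1ccccc1Oc1ccccc1OC | intermediate
12 | 2,2'-oxydiphenol | Oc1ccccc1Oc1ccccc1O | intermediate
13 | 1,1'-oxybis[2-(methoxymethoxy)benzene] | COCOc1ccccc1Oc1ccccc1OCOC | intermediate
14 | 3,3'-dilithio derivative of 13 (lithium ortho to each MOM ether) | [Li]c1cccc(Oc2cccc([Li])c2OCOC)c1OCOC | intermediate
15 | tetramethyl [oxybis(2-(methoxymethoxy)-3,1-phenylene)]bis(boronate) | COB(OC)c1cccc(Oc2cccc(B(OC)OC)c2OCOC)c1OCOC | intermediate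
16 | 3,3'-oxybis[2-(methoxymethoxy)phenol] | COCOc1c(O)cccc1Oc1cccc(O)c1OCOC | intermediate
17 | bis{3-{[(2E)-4-(4-benzyloxy-2-bromophenyl)but-2-en-1-yl]oxy}-2-(methoxymethoxy)phenyl} ether | O(c1cccc(OC/C=C/Cc2ccc(OCc3ccccc3)cc2Br)c1OCOC)c1cccc(OC/C=C/Cc2ccc(OCc3ccccc3)cc2Br)c1OCOC | intermediate
18 | bis{3-{[(2E)-4-(4-benzyloxy-2-bromophenyl)but-2-en-1-yl]oxy}-2-hydroxyphenyl} ether | O(c1cccc(OC/C=C/Cc2ccc(OCc3ccccc3)cc2Br)c1O)c1cccc(OC/C=C/Cc2ccc(OCc3ccccc3)cc2Br)c1O | intermediate
19 | 18 with each phenol oxygen bound to a (4S,5S)-4,5-diphenyl-1,3-ditosyl-1,3,2-diazaborolidin-2-yl group | O(c1cccc(OC/C=C/Cc2ccc(OCc3ccccc3)cc2Br)c1OB1N(S(=O)(=O)c2ccc(C)cc2)[C@@H](c2ccccc2)[C@H](c2ccccc2)N1S(=O)(=O)c1ccc(C)cc1)c1cccc(OC/C=C/Cc2ccc(OCc3ccccc3)cc2Br)c1OB1N(S(=O)(=O)c2ccc(C)cc2)[C@@H](c2ccccc2)[C@H](c2ccccc2)N1S(=O)(=O)c1ccc(C)cc1 | intermediate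
20 | 21 with each inner (3') oxygen still bound to the (4S,5S)-diazaborolidin-2-yl group | Oc1c([C@@H](Cc2ccc(OCc3ccccc3)cc2Br)C=C)ccc(Oc2ccc([C@@H](Cc3ccc(OCc4ccccc4)cc3Br)C=C)c(O)c2OB2N(S(=O)(=O)c3ccc(C)cc3)[C@@H](c3ccccc3)[C@H](c3ccccc3)N2S(=O)(=O)c2ccc(C)cc2)c1OB1N(S(=O)(=O)c2ccc(C)cc2)[C@@H](c2ccccc2)[C@H](c2ccccc2)N1S(=O)(=O)c1ccc(C)cc1 | intermediate
21 | bis{4-[(2S)-1-(4-benzyloxy-2-bromophenyl)but-3-en-2-yl]-2,3-dihydroxyphenyl} ether | Oc1c([C@@H](Cc2ccc(OCc3ccccc3)cc2Br)C=C)ccc(Oc2ccc([C@@H](Cc3ccc(OCc4ccccc4)cc3Br)C=C)c(O)c2O)c1O | intermediate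
22 | bis{2-(benzyloxy)-4-[(2S)-1-(4-benzyloxy-2-bromophenyl)but-3-en-2-yl]-3-hydroxyphenyl} ether | Oc1c([C@@H](Cc2ccc(OCc3ccccc3)cc2Br)C=C)ccc(Oc2ccc([C@@H](Cc3ccc(OCc4ccccc4)cc3Br)C=C)c(O)c2OCc2ccccc2)c1OCc1ccccc1 | intermediate
23 | bis{2-(benzyloxy)-4-[(2S)-1-(4-benzyloxy-2-bromophenyl)but-3-en-2-yl]-3-methoxyphenyl} ether | COc1c([C@@H](Cc2ccc(OCc3ccccc3)cc2Br)C=C)ccc(Oc2ccc([C@@H](Cc3ccc(OCc4ccccc4)cc3Br)C=C)c(OC)c2OCc2ccccc2)c1OCc1ccccc1 | intermediate
24 | bis{2-(benzyloxy)-4-[(2R)-1-(4-benzyloxy-2-bromophenyl)-3,4-dihydroxybutan-2-yl]-3-methoxyphenyl} ether (both configurations at each new carbinol carbon) | COc1c([C@@H](Cc2ccc(OCc3ccccc3)cc2Br)C(O)CO)ccc(Oc2ccc([C@@H](Cc3ccc(OCc4ccccc4)cc3Br)C(O)CO)c(OC)c2OCc2ccccc2)c1OCc1ccccc1 | intermediate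
25 | bis{2-(benzyloxy)-4-[(2R)-1-(4-benzyloxy-2-bromophenyl)-3-oxopropan-2-yl]-3-methoxyphenyl} ether | COc1c([C@@H](Cc2ccc(OCc3ccccc3)cc2Br)C=O)ccc(Oc2ccc([C@@H](Cc3ccc(OCc4ccccc4)cc3Br)C=O)c(OC)c2OCc2ccccc2)c1OCc1ccccc1 | intermediate
26 | bis{2-(benzyloxy)-4-[(2R)-1-(4-benzyloxy-2-bromophenyl)-3-hydroxypropan-2-yl]-3-methoxyphenyl} ether | COc1c([C@@H](Cc2ccc(OCc3ccccc3)cc2Br)CO)ccc(Oc2ccc([C@@H](Cc3ccc(OCc4ccccc4)cc3Br)CO)c(OC)c2OCc2ccccc2)c1OCc1ccccc1 | intermediate
27 | bis{2-(benzyloxy)-4-[(3R)-7-(benzyloxy)-3,4-dihydro-2H-chromen-3-yl]-3-methoxyphenyl} ether | COc1c([C@@H]2COc3cc(OCc4ccccc4)ccc3C2)ccc(Oc2ccc([C@@H]3COc4cc(OCc5ccccc5)ccc4C3)c(OC)c2OCc2ccccc2)c1OCc1ccccc1 | intermediate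
28 | bis{2-hydroxy-4-[(3R)-7-hydroxy-3,4-dihydro-2H-chromen-3-yl]-3-methoxyphenyl} ether (CNP0116832.1) | COc1c([C@@H]2COc3cc(O)ccc3C2)ccc(Oc2ccc([C@@H]3COc4cc(O)ccc4C3)c(OC)c2O)c1O | target

## Step count and risks

Total step count: 19. Longest linear sequence: 15 steps (steps 1–6, then 11–19); the core branch (steps 7–10) joins at step 11.

**Step 13 (key step).**
Risk: incomplete twofold complexation and eroded facial selectivity. Two bulky diazaborolidine units must sit on phenols flanking the same bridging oxygen, and that diaryl ether oxygen can compete with the allyl ether oxygen for boron. Lewis-acid ionisation of the allyl ether is a lesser hazard.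
Fallback (substrate control instead of reagent control), from 4 and 16, returning at 21: Copper-mediated coupling of 4 with (S)-but-3-yn-2-ol, as in step 4, gives (2S)-5-[4-(benzyloxy)-2-bromophenyl]pent-3-yn-2-ol F1. Hydroalumination as in step 5 gives (2S,3E)-5-[4-(benzyloxy)-2-bromophenyl]pent-3-en-2-ol F2. Twofold Mitsunobu etherification of 16 with two molecules of F2 (PPh3, DIAD, inversion) gives bis{3-{[(2R,3E)-5-(4-benzyloxy-2-bromophenyl)pent-3-en-2-yl]oxy}-2-(methoxymethoxy)phenyl} ether F3. Heating F3 in N,N-diethylaniline effects the thermal aromatic Claisen rearrangement through a chair with the methyl group equatorial. Chirality is transferred to the (S)-benzylic carbons, leaving E-propenyl groups in the 2'-hydroxy-3'-MOM compound bis{4-[(2S,3E)-1-(4-benzyloxy-2-bromophenyl)pent-3-en-2-yl]-3-hydroxy-2-(methoxymethoxy)phenyl} ether F4. Ethenolysis (ethylene, second-generation Hoveyda–Grubbs catalyst) trims propenyl to vinyl, giving bis{4-[(2S)-1-(4-benzyloxy-2-bromophenyl)but-3-en-2-yl]-3-hydroxy-2-(methoxymethoxy)phenyl} ether F5. Acid methanolysis of the MOM groups, as in step 12, returns to 21. The differentiated phenol pattern of F5 would also allow direct 2'-O-methylation; the return chosen here keeps the later steps unchanged.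

**Step 14.**
Risk: benzylation at the wrong catechol oxygen or at both, because the acidity and steric differences between O3' and O2' are modest.
Fallback (temporary engagement of O2' by the neighbouring alkene), from 21, returning at 22: Iodoetherification (I2, NaHCO3, MeCN, 0 °C) lets only the 2'-hydroxyl reach the vinyl group (5-exo). It gives 6,6'-oxybis{(3R)-3-[(4-benzyloxy-2-bromophenyl)methyl]-2-(iodomethyl)-2,3-dihydro-1-benzofuran-7-ol} F6. The cyclisation is expected to outrun oxidation of the catechol by iodine. The single remaining phenol is benzylated (BnBr, K2CO3, DMF) to 6,6'-oxybis{(3R)-7-(benzyloxy)-3-[(4-benzyloxy-2-bromophenyl)methyl]-2-(iodomethyl)-2,3-dihydro-1-benzofuran} F7. Zinc dust in AcOH/EtOH effects reductive β-elimination, regenerating the vinyl group and the 2'-phenol, which is 22.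

**Step 17.**
Risk: partial epimerisation at C3 by enolisation of the α-aryl aldehyde 25 before it is reduced. Both centres must survive, so even modest erosion produces the meso diastereomer.
Fallback (no free aldehyde), from 23, returning at 26: Ozonolysis in CH2Cl2 at −78 °C without a participating solvent gives bis{2-(benzyloxy)-4-[(1R)-2-(4-benzyloxy-2-bromophenyl)-1-(1,2,4-trioxolan-3-yl)ethyl]-3-methoxyphenyl} ether F8. NaBH4 added at low temperature reduces the ozonide directly to 26, so the aldehyde never accumulates without hydride present. The price is the selectivity of ozone against the electron-rich B rings, which is why this is not the first choice.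

**Step 10.**
Risk: incomplete second lithiation, or metalation ortho to the bridging oxygen, giving mono-hydroxylated or regioisomeric phenols.
Fallback (electrophilic ortho-functionalisation instead of metalation), from 12, returning at 16: Magnesium-mediated ortho-formylation (MgCl2, Et3N, paraformaldehyde, MeCN, reflux) gives 3,3'-oxybis(2-hydroxybenzaldehyde) F9; the only free position ortho to each phenol is formylated. MOM protection gives 3,3'-oxybis[2-(methoxymethoxy)benzaldehyde] F10. Baeyer–Villiger oxidation with mCPBA gives oxybis[2-(methoxymethoxy)-3,1-phenylene] diformate F11. Methanolysis (K2CO3, MeOH) gives 16.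

**Step 4.**
Risk: base-induced propargyl–allene isomerisation at the doubly activated methylene of 6, or O-benzylation of propargyl alcohol.
Fallback (E alkene installed directly by sp3–sp2 coupling), from 4, returning at 7: Suzuki–Miyaura coupling with commercial (E)-3-(tert-butyldimethylsilyloxy)prop-1-enylboronic acid pinacol ester (Pd(PPh3)4, K2CO3, THF/H2O) gives tert-butyl{[(2E)-4-(4-benzyloxy-2-bromophenyl)but-2-en-1-yl]oxy}dimethylsilane F12. The benzylic bromide undergoes oxidative addition ahead of the hindered aryl bromide. TBAF gives 7, bypassing 6 and step 5.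

## Further compounds

F1 | step 13 | (2S)-5-[4-(benzyloxy)-2-bromophenyl]pent-3-yn-2-ol | C[C@H](O)C#CCc1ccc(OCc2ccccc2)cc1Br
F2 | step 13 | (2S,3E)-5-[4-(benzyloxy)-2-bromophenyl]pent-3-en-2-ol | C[C@H](O)/C=C/Cc1ccc(OCc2ccccc2)cc1Br
F3 | step 13 | bis{3-{[(2R,3E)-5-(4-benzyloxy-2-bromophenyl)pent-3-en-2-yl]oxy}-2-(methoxymethoxy)phenyl} ether | COCOc1c(O[C@H](C)/C=C/Cc2ccc(OCc3ccccc3)cc2Br)cccc1Oc1cccc(O[C@H](C)/C=C/Cc2ccc(OCc3ccccc3)cc2Br)c1OCOC
F4 | step 13 | bis{4-[(2S,3E)-1-(4-benzyloxy-2-bromophenyl)pent-3-en-2-yl]-3-hydroxy-2-(methoxymethoxy)phenyl} ether | Oc1c([C@@H](Cc2ccc(OCc3ccccc3)cc2Br)/C=C/C)ccc(Oc2ccc([C@@H](Cc3ccc(OCc4ccccc4)cc3Br)/C=C/C)c(O)c2OCOC)c1OCOC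
F5 | step 13 | bis{4-[(2S)-1-(4-benzyloxy-2-bromophenyl)but-3-en-2-yl]-3-hydroxy-2-(methoxymethoxy)phenyl} ether | Oc1c([C@@H](Cc2ccc(OCc3ccccc3)cc2Br)C=C)ccc(Oc2ccc([C@@H](Cc3ccc(OCc4ccccc4)cc3Br)C=C)c(O)c2OCOC)c1OCOC
F6 | step 14 | 6,6'-oxybis{(3R)-3-[(4-benzyloxy-2-bromophenyl)methyl]-2-(iodomethyl)-2,3-dihydro-1-benzofuran-7-ol} (epimers at C2) | Oc1c(Oc2ccc3c(c2O)OC(CI)[C@@H]3Cc2ccc(OCc4ccccc4)cc2Br)ccc2c1OC(CI)[C@@H]2Cc1ccc(OCc2ccccc2)cc1Br
F7 | step 14 | 6,6'-oxybis{(3R)-7-(benzyloxy)-3-[(4-benzyloxy-2-bromophenyl)methyl]-2-(iodomethyl)-2,3-dihydro-1-benzofuran} (epimers at C2) | C(c1ccccc1)Oc1c(Oc2ccc3c(c2OCc2ccccc2)OC(CI)[C@@H]3Cc2ccc(OCc4ccccc4)cc2Br)ccc2c1OC(CI)[C@@H]2Cc1ccc(OCc2ccccc2)cc1Br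
F8 | step 17 | bis{2-(benzyloxy)-4-[(1R)-2-(4-benzyloxy-2-bromophenyl)-1-(1,2,4-trioxolan-3-yl)ethyl]-3-methoxyphenyl} ether (epimers at the trioxolane carbon) | COc1c([C@@H](Cc2ccc(OCc3ccccc3)cc2Br)C2OCOO2)ccc(Oc2ccc([C@@H](Cc3ccc(OCc4ccccc4)cc3Br)C3OCOO3)c(OC)c2OCc2ccccc2)c1OCc1ccccc1
F9 | step 10 | 3,3'-oxybis(2-hydroxybenzaldehyde) | O=Cc1cccc(Oc2cccc(C=O)c2O)c1O
F10 | step 10 | 3,3'-oxybis[2-(methoxymethoxy)benzaldehyde] | COCOc1c(C=O)cccc1Oc1cccc(C=O)c1OCOC
F11 | step 10 | oxybis[2-(methoxymethoxy)-3,1-phenylene] diformate | COCOc1c(OC=O)cccc1Oc1cccc(OC=O)c1OCOC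
F12 | step 4 | tert-butyl{[(2E)-4-(4-benzyloxy-2-bromophenyl)but-2-en-1-yl]oxy}dimethylsilane | CC(C)(C)[Si](C)(C)OC/C=C/Cc1ccc(OCc2ccccc2)cc1Br
A1 | alternative 1 | bis{2-(benzyloxy)-3-methoxy-4-[(3R)-7-oxo-3,4,4a,5,6,7-hexahydro-2H-chromen-3-yl]phenyl} ether (epimers at C4a) | COc1c([C@@H]2COC3=CC(=O)CCC3C2)ccc(Oc2ccc([C@@H]3COC4=CC(=O)CCC4C3)c(OC)c2OCc2ccccc2)c1OCc1ccccc1
A2 | alternative 1 | bis{2-(benzyloxy)-4-[(2R)-1-(4-ethoxy-2-oxocyclohex-3-en-1-yl)-3-hydroxypropan-2-yl]-3-methoxyphenyl} ether (epimers at the ring carbon) | CCOC1=CC(=O)C(C[C@@H](CO)c2ccc(Oc3ccc([C@H](CO)CC4CCC(OCC)=CC4=O)c(OC)c3OCc3ccccc3)c(OCc3ccccc3)c2OC)CC1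
A3 | alternative 2 | bis{2-hydroxy-3-methoxy-4-[(3R)-7-(triisopropylsilyloxy)-3,4-dihydro-2H-chromen-3-yl]phenyl} ether | COc1c([C@@H]2COc3cc(O[Si](C(C)C)(C(C)C)C(C)C)ccc3C2)ccc(Oc2ccc([C@@H]3COc4cc(O[Si](C(C)C)(C(C)C)C(C)C)ccc4C3)c(OC)c2O)c1O
A4 | alternative 2 | bis{3-methoxy-4-[(3R)-7-(triisopropylsilyloxy)-3,4-dihydro-2H-chromen-3-yl]phenyl} ether | COc1cc(Oc2ccc([C@@H]3COc4cc(O[Si](C(C)C)(C(C)C)C(C)C)ccc4C3)c(OC)c2)ccc1[C@@H]1COc2cc(O[Si](C(C)C)(C(C)C)C(C)C)ccc2C1
A5 | alternative 3 | di-tert-butyl (2R,2'R)-2,2'-[oxybis(2-benzyloxy-3-methoxy-4,1-phenylene)]bis{3-[4-(benzyloxy)-2-(methoxymethoxy)phenyl]propanoate} | COc1c([C@@H](Cc2ccc(OCc3ccccc3)cc2OCOC)C(=O)OC(C)(C)C)ccc(Oc2ccc([C@@H](Cc3ccc(OCc4ccccc4)cc3OCOC)C(=O)OC(C)(C)C)c(OC)c2OCc2ccccc2)c1OCc1ccccc1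
A6 | alternative 3 | di-tert-butyl 2,2'-[oxybis(2-benzyloxy-3-methoxy-4,1-phenylene)]bis(prop-2-enoate) | COc1c(C(=C)C(=O)OC(C)(C)C)ccc(Oc2ccc(C(=C)C(=O)OC(C)(C)C)c(OC)c2OCc2ccccc2)c1OCc1ccccc1
A7 | alternative 3 | [4-(benzyloxy)-2-(methoxymethoxy)phenyl]boronic acid | OB(O)c1ccc(OCc2ccccc2)cc1OCOC
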